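**Plan**

1. Numbering used here: carbocycle C5 (CH–isopropenyl)–C6 (CH–O, lactone)–C7 (ring-fusion CH)–C8 (CH–OAc)–C9 (CH2)–C10 (C(Me)(vinyl)); lactone O–C6–C7–C11 (C(Me)(O-angeloyl))–C12 (C=O).
2. Retrosynthesis: first the two acyl groups are removed (angelate on C11–O, acetate on C8–O); then C7–C8 and C11–OH are cut together; then the butenolide is opened (C12 from CO, C6–C7 by alkynyl addition); last C5–C10 is cut by an Ireland–Claisen transform back to an allylic ester.
3. Enabling feature: O–C8 is γ to the lactone carbonyl C12 through C7–C11, a 1,4-dioxygen pattern. C8 is therefore an aldehyde-derived ketyl and C7 the β-carbon of an α-methylbutenolide, and the enolate left at C11 after ring closure is where the tertiary oxygen is put in.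
4. Forward: the chain is assembled (C5–C10, then C6–C7), the butenolide ring is closed, the carbocycle is closed last by reductive radical–polar crossover cyclization with oxygenation, and two acylations finish.
5. Stereochemistry: C5 and C10 come from the chair Claisen transition state under a chiral boron enolate (absolute control); C6 from Felkin–Anh addition next to C5; C7, C8 and C11 from the key step (cis ring fusion dictated by C6, chair-like transition state, convex-face oxygenation).

Key step: step 11

Assumption: the (S,S)-configured diazaborolidine controller (treated as a purchasable, recoverable reagent) is taken to deliver the (2R,3R)-acid 7; should its facial sense prove opposite, the (R,R)-antipode is used with no other change.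

**Step 1**
Reactants: 1 4-(tert-butyldimethylsilyloxy)but-1-yne
Product: 3 (E)-5-[(tert-butyldimethylsilyl)oxy]-3-methylpent-2-en-1-ol, via alkenyldimethylalane 2 (not isolated)
Conditions: AlMe3, Cp2ZrCl2 (cat.), CH2Cl2, 0 °C → rt; then n-butyllithium, (CH2O)n, THF, −30 °C → rt
Reagents that add atoms: trimethylaluminium C[Al](C)C; paraformaldehyde (as formaldehyde) C=O
Why: Negishi carboalumination adds methyl and aluminium syn across the terminal alkyne with aluminium at the terminus, and hydroxymethylation of the derived alanate with retention should give only the (E)-trisubstituted allylic alcohol whose geometry later sets C10.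

**Step 2**
Reactants: 3 (E)-5-[(tert-butyldimethylsilyl)oxy]-3-methylpent-2-en-1-ol; 4 3-methylbut-3-enoic acid
Product: 5 (E)-5-[(tert-butyldimethylsilyl)oxy]-3-methylpent-2-en-1-yl 3-methylbut-3-enoate
Conditions: DCC, DMAP (cat.), CH2Cl2, 0 °C
Reagents that add atoms: none
Why: Steglich esterification of a primary allylic alcohol runs under near-neutral conditions that should leave the silyl ether and both alkenes untouched.

**Step 3**
Reactants: 5 (E)-5-[(tert-butyldimethylsilyl)oxy]-3-methylpent-2-en-1-yl 3-methylbut-3-enoate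
Product: 7 (2R,3R)-3-{2-[(tert-butyldimethylsilyl)oxy]ethyl}-3-methyl-2-(prop-1-en-2-yl)pent-4-enoic acid, via boron enolate 6 (not isolated)
Conditions: (S,S)-N,N'-bis[3,5-bis(trifluoromethyl)phenylsulfonyl]-1,2-diphenylethane-1,2-diamine, BBr3, CH2Cl2, rt, then evaporation; 5, Et3N, toluene–hexane, −78 °C; then 4 °C, 2–3 d; aqueous work-up
Reagents that add atoms: none
Why: In this enantioselective Ireland–Claisen rearrangement, soft enolization in a non-polar medium should give the E(O) boron ketene acetal (isopropenyl cis to the allyloxy oxygen), whose chair [3,3] transition state (C9 chain equatorial from the (E)-alkene, methyl axial) forms C5–C10 with methyl and isopropenyl in the required relative sense, while the C2-symmetric boron ligand shields one enolate face and so fixes both centres absolutely.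

**Step 4**
Reactants: 7 (2R,3R)-3-{2-[(tert-butyldimethylsilyl)oxy]ethyl}-3-methyl-2-(prop-1-en-2-yl)pent-4-enoic acid
Product: 8 (2R,3R)-3-{2-[(tert-butyldimethylsilyl)oxy]ethyl}-3-methyl-2-(prop-1-en-2-yl)pent-4-en-1-ol
Conditions: LiAlH4, Et2O, 0 °C → rt
Reagents that add atoms: none
Why: Hydride reduction of the acid proceeds through the carboxylate, so C5 should not epimerize, and the alkenes and silyl ether are inert.

**Step 5**
Reactants: 8 (2R,3R)-3-{2-[(tert-butyldimethylsilyl)oxy]ethyl}-3-methyl-2-(prop-1-en-2-yl)pent-4-en-1-ol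
Product: 9 (2R,3R)-3-{2-[(tert-butyldimethylsilyl)oxy]ethyl}-3-methyl-2-(prop-1-en-2-yl)pent-4-enal
Conditions: Dess–Martin periodinane, pyridine, CH2Cl2, 0 °C (used at once)
Reagents that add atoms: none
Why: Buffered Dess–Martin oxidation is mild enough that the β,γ-unsaturated aldehyde should neither epimerize at C5 nor move its alkene into conjugation.

**Step 6**
Reactants: 9 (2R,3R)-3-{2-[(tert-butyldimethylsilyl)oxy]ethyl}-3-methyl-2-(prop-1-en-2-yl)pent-4-enal
Product: 10 (4S,5R,6R)-6-{2-[(tert-butyldimethylsilyl)oxy]ethyl}-6-methyl-5-(prop-1-en-2-yl)oct-7-en-2-yn-4-ol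
Conditions: 1-propynylmagnesium bromide, THF, −78 °C
Reagents that add atoms: 1-propynylmagnesium bromide CC#C[Mg]Br
Why: In this Felkin–Anh-controlled Grignard addition the quaternary C10 group is the large substituent anti to the incoming alkynyl, which passes over H-5, and this should give the C6 carbinol with the configuration of the target.

**Step 7**
Reactants: 10 (4S,5R,6R)-6-{2-[(tert-butyldimethylsilyl)oxy]ethyl}-6-methyl-5-(prop-1-en-2-yl)oct-7-en-2-yn-4-ol
Product: 12 (2Z,4S,5R,6R)-6-{2-[(tert-butyldimethylsilyl)oxy]ethyl}-2-iodo-6-methyl-5-(prop-1-en-2-yl)octa-2,7-dien-4-ol, via cyclic alkenylaluminate 11 (not isolated)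
Conditions: NaAlH2(OCH2CH2OMe)2 (Red-Al), THF, 0 °C → rt; then I2, −78 °C
Reagents that add atoms: iodine II
Why: Hydroxyl-directed trans-hydroalumination of the propargylic alcohol delivers hydride to C7 and aluminium to C11 inside a five-membered oxa-aluminacycle, and iodinolysis with retention should give the (Z)-γ-hydroxy vinyl iodide.

**Step 8**
Reactants: 12 (2Z,4S,5R,6R)-6-{2-[(tert-butyldimethylsilyl)oxy]ethyl}-2-iodo-6-methyl-5-(prop-1-en-2-yl)octa-2,7-dien-4-ol
Product: 13 (5R)-5-[(3R,4R)-4-{2-[(tert-butyldimethylsilyl)oxy]ethyl}-2,4-dimethylhexa-1,5-dien-3-yl]-3-methylfuran-2(5H)-one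
Conditions: PdCl2(PPh3)2 (cat.), CO (1 atm), K2CO3, THF, rt
Reagents that add atoms: carbon monoxide [C-]#[O+]
Why: In this palladium-catalysed carbonylative lactonization, oxidative addition of the vinyl iodide to zerovalent palladium, CO insertion and capture of the acyl-palladium by the cis hydroxyl should close the α-methylbutenolide at room temperature, faster than any Heck pathway and without touching C6.

**Step 9**
Reactants: 13 (5R)-5-[(3R,4R)-4-{2-[(tert-butyldimethylsilyl)oxy]ethyl}-2,4-dimethylhexa-1,5-dien-3-yl]-3-methylfuran-2(5H)-one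
Product: 14 (5R)-5-[(3R,4R)-4-(2-hydroxyethyl)-2,4-dimethylhexa-1,5-dien-3-yl]-3-methylfuran-2(5H)-one
Conditions: HF·pyridine, THF, 0 °C → rt
Reagents that add atoms: none
Why: Acidic fluoride desilylation frees the primary alcohol without the basic conditions that could deprotonate the butenolide at C6 and scramble that centre.

**Step 10**
Reactants: 14 (5R)-5-[(3R,4R)-4-(2-hydroxyethyl)-2,4-dimethylhexa-1,5-dien-3-yl]-3-methylfuran-2(5H)-one
Product: 15 (3R,4R)-3-ethenyl-3,5-dimethyl-4-[(2R)-4-methyl-5-oxo-2,5-dihydrofuran-2-yl]hex-5-enal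
Conditions: Dess–Martin periodinane, pyridine, CH2Cl2, 0 °C → rt
Reagents that add atoms: none
Why: Dess–Martin oxidation of the primary alcohol should give the C8 aldehyde, which cannot epimerize (quaternary β-carbon), under conditions the butenolide tolerates.

**Step 11**
Reactants: 15 (3R,4R)-3-ethenyl-3,5-dimethyl-4-[(2R)-4-methyl-5-oxo-2,5-dihydrofuran-2-yl]hex-5-enal
Product: 17 (3S,3aR,4S,6R,7R,7aS)-6-ethenyl-3,4-dihydroxy-3,6-dimethyl-7-(prop-1-en-2-yl)hexahydro-1-benzofuran-2(3H)-one, via samarium enolate 16 (not isolated)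
Conditions: SmI2 (2.2 equiv), HMPA, THF, −78 °C, slow addition of 15; then trans-3-phenyl-2-(phenylsulfonyl)oxaziridine, −78 → −40 °C; aq. NH4Cl
Reagents that add atoms: trans-3-phenyl-2-(phenylsulfonyl)oxaziridine O=S(=O)(N1OC1c1ccccc1)c1ccccc1
Why: Proposed new method: electron transfer from divalent samarium to the aldehyde gives the C8 ketyl, which adds 6-exo-trig to C7, the β-carbon of the butenolide; the tertiary α-lactone radical at C11 is reduced by a second SmI2 to the trivalent samarium enolate 16 (radical–polar crossover), and, with no proton source present, this enolate is oxygenated at C11 by oxygen transfer from the N-sulfonyloxaziridine. The closest known reaction types are the SmI2–HMPA ketyl–olefin cyclization onto unsaturated esters and lactones with protic or aldol capture of the samarium enolate, and the oxaziridine hydroxylation of lithium or potassium lactone enolates; only the oxygen capture of the samarium enolate in the same flask is new, and it is argued from the known nucleophilicity of such enolates toward carbonyl electrophiles. One ring closes, the carbocycle, in 6-exo-trig mode, and because C8 can reach C7 only on the butenolide face that carries the C5 tether at C6, H-6 and H-7 should end up cis (C7 is controlled by C6). At C8, the planar butenolide fixes a chair-like transition state in which the bulky O–Sm(HMPA)n group sits equatorial and points away from the lactone, the axial alternative being syn to the axial vinyl on C10 and to the lactone oxygen, so C8–O should be trans to C7–C11. At C11, the oxidant should approach the enolate on the convex face of the cis-fused bicycle, anti to C8 and its samarium alkoxide, which places the new hydroxyl cis to H-7 and the methyl on the concave face. The step needs chemoselectivity for the electron-poor butenolide over the vinyl and isopropenyl groups, secured by the polarity match with the nucleophilic ketyl and by the lack of a favourable exo path to either isolated alkene, and it needs the enolate to survive until oxidation, secured by leaving out alcohol additives and adding the substrate slowly at −78 °C.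

**Step 12**
Reactants: 17 (3S,3aR,4S,6R,7R,7aS)-6-ethenyl-3,4-dihydroxy-3,6-dimethyl-7-(prop-1-en-2-yl)hexahydro-1-benzofuran-2(3H)-one
Product: 18 (3S,3aR,4S,6R,7R,7aS)-6-ethenyl-3-hydroxy-3,6-dimethyl-2-oxo-7-(prop-1-en-2-yl)octahydro-1-benzofuran-4-yl acetate
Conditions: Ac2O, pyridine, DMAP (cat.), CH2Cl2, 0 °C
Reagents that add atoms: acetic anhydride CC(=O)OC(C)=O
Why: Acylation at 0 °C should take place only at the equatorial secondary C8 hydroxyl and leave the hindered tertiary α-hydroxy lactone free.

**Step 13**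
Reactants: 18 (3S,3aR,4S,6R,7R,7aS)-6-ethenyl-3-hydroxy-3,6-dimethyl-2-oxo-7-(prop-1-en-2-yl)octahydro-1-benzofuran-4-yl acetate; 19 angelic acid [(2Z)-2-methylbut-2-enoic acid]
Product: 21 (3S,3aR,4S,6R,7R,7aS)-4-acetoxy-6-ethenyl-3,6-dimethyl-2-oxo-7-(prop-1-en-2-yl)octahydro-1-benzofuran-3-yl (2Z)-2-methylbut-2-enoate, via mixed anhydride 20 (not isolated)
Conditions: 19, 2,4,6-trichlorobenzoyl chloride, Et3N, toluene, rt; then 18, 90 °C
Reagents that add atoms: none
Why: Yamaguchi esterification through the trichlorobenzoyl mixed anhydride acylates the tertiary hydroxyl at the angeloyl carbonyl without a nucleophilic catalyst, which should avoid the addition–elimination path that turns the (Z)-angelate into the (E)-tiglate.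

**Compound list**

1 | 4-(tert-butyldimethylsilyloxy)but-1-yne | C#CCCO[Si](C)(C)C(C)(C)C | starting material
2 | (E)-[4-(tert-butyldimethylsilyloxy)-2-methylbut-1-en-1-yl]dimethylalane (not isolated) | C[Al](C)/C=C(\C)CCO[Si](C)(C)C(C)(C)C | intermediate
3 | (E)-5-[(tert-butyldimethylsilyl)oxy]-3-methylpent-2-en-1-ol | OC/C=C(\C)CCO[Si](C)(C)C(C)(C)C | intermediate
4 | 3-methylbut-3-enoic acid | C=C(C)CC(=O)O | starting material
5 | (E)-5-[(tert-butyldimethylsilyl)oxy]-3-methylpent-2-en-1-yl 3-methylbut-3-enoate | C=C(C)CC(=O)OC/C=C(\C)CCO[Si](C)(C)C(C)(C)C | intermediate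
6 | E(O) boron ketene acetal of 5 carrying the (4S,5S)-1,3-bis[3,5-bis(trifluoromethyl)phenylsulfonyl]-4,5-diphenyl-1,3,2-diazaborolidin-2-yl group (not isolated) | C=C(C)/C=C(\OC/C=C(\C)CCO[Si](C)(C)C(C)(C)C)OB1N(S(=O)(=O)c2cc(cc(c2)C(F)(F)F)C(F)(F)F)[C@@H](c2ccccc2)[C@H](c2ccccc2)N1S(=O)(=O)c1cc(cc(c1)C(F)(F)F)C(F)(F)F | intermediate
7 | (2R,3R)-3-{2-[(tert-butyldimethylsilyl)oxy]ethyl}-3-methyl-2-(prop-1-en-2-yl)pent-4-enoic acid | C=C[C@@](C)(CCO[Si](C)(C)C(C)(C)C)[C@@H](C(C)=C)C(=O)O | intermediate
8 | (2R,3R)-3-{2-[(tert-butyldimethylsilyl)oxy]ethyl}-3-methyl-2-(prop-1-en-2-yl)pent-4-en-1-ol | C=C[C@@](C)(CCO[Si](C)(C)C(C)(C)C)[C@@H](C(C)=C)CO | intermediate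
9 | (2R,3R)-3-{2-[(tert-butyldimethylsilyl)oxy]ethyl}-3-methyl-2-(prop-1-en-2-yl)pent-4-enal | C=C[C@@](C)(CCO[Si](C)(C)C(C)(C)C)[C@@H](C(C)=C)C=O | intermediate
10 | (4S,5R,6R)-6-{2-[(tert-butyldimethylsilyl)oxy]ethyl}-6-methyl-5-(prop-1-en-2-yl)oct-7-en-2-yn-4-ol | C=C[C@@](C)(CCO[Si](C)(C)C(C)(C)C)[C@@H](C(C)=C)[C@H](O)C#CC | intermediate
11 | sodium cyclic alkenylaluminate (five-membered O–Al–C11=C7–C6 ring, two 2-methoxyethoxy groups on Al) (not isolated) | C=C[C@@](C)(CCO[Si](C)(C)C(C)(C)C)[C@@H](C(C)=C)[C@@H]1O[Al-](OCCOC)(OCCOC)C(C)=C1.[Na+] | intermediate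
12 | (2Z,4S,5R,6R)-6-{2-[(tert-butyldimethylsilyl)oxy]ethyl}-2-iodo-6-methyl-5-(prop-1-en-2-yl)octa-2,7-dien-4-ol | C=C[C@@](C)(CCO[Si](C)(C)C(C)(C)C)[C@@H](C(C)=C)[C@H](O)/C=C(/C)I | intermediate
13 | (5R)-5-[(3R,4R)-4-{2-[(tert-butyldimethylsilyl)oxy]ethyl}-2,4-dimethylhexa-1,5-dien-3-yl]-3-methylfuran-2(5H)-one | C=C[C@@](C)(CCO[Si](C)(C)C(C)(C)C)[C@@H](C(C)=C)[C@@H]1OC(=O)C(C)=C1 | intermediate
14 | (5R)-5-[(3R,4R)-4-(2-hydroxyethyl)-2,4-dimethylhexa-1,5-dien-3-yl]-3-methylfuran-2(5H)-one | C=C[C@@](C)(CCO)[C@@H](C(C)=C)[C@@H]1OC(=O)C(C)=C1 | intermediate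
15 | (3R,4R)-3-ethenyl-3,5-dimethyl-4-[(2R)-4-methyl-5-oxo-2,5-dihydrofuran-2-yl]hex-5-enal | C=C[C@@](C)(CC=O)[C@@H](C(C)=C)[C@@H]1OC(=O)C(C)=C1 | intermediate
16 | bis(diiodosamarium) enolate–alkoxide of the cyclized lactone (trivalent samarium on the C8 oxygen and on the enolate oxygen) (not isolated) | C=C[C@@]1(C)C[C@H](O[Sm](I)I)[C@@H]2[C@@H](OC(O[Sm](I)I)=C2C)[C@@H]1C(=C)C | intermediate
17 | (3S,3aR,4S,6R,7R,7aS)-6-ethenyl-3,4-dihydroxy-3,6-dimethyl-7-(prop-1-en-2-yl)hexahydro-1-benzofuran-2(3H)-one | C=C[C@@]1(C)C[C@H](O)[C@@H]2[C@@H](OC(=O)[C@@]2(C)O)[C@@H]1C(=C)C | intermediate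
18 | (3S,3aR,4S,6R,7R,7aS)-6-ethenyl-3-hydroxy-3,6-dimethyl-2-oxo-7-(prop-1-en-2-yl)octahydro-1-benzofuran-4-yl acetate | C=C[C@@]1(C)C[C@H](OC(C)=O)[C@@H]2[C@@H](OC(=O)[C@@]2(C)O)[C@@H]1C(=C)C | intermediate
19 | angelic acid, (2Z)-2-methylbut-2-enoic acid | C/C=C(/C)C(=O)O | starting material
20 | (2Z)-2-methylbut-2-enoic 2,4,6-trichlorobenzoic anhydride (not isolated) | C/C=C(/C)C(=O)OC(=O)c1c(Cl)cc(Cl)cc1Cl | intermediate
21 | (3S,3aR,4S,6R,7R,7aS)-4-acetoxy-6-ethenyl-3,6-dimethyl-2-oxo-7-(prop-1-en-2-yl)octahydro-1-benzofuran-3-yl (2Z)-2-methylbut-2-enoate | C=C[C@@]1(C)C[C@H](OC(C)=O)[C@@H]2[C@@H](OC(=O)[C@@]2(C)OC(=O)/C(C)=C\C)[C@@H]1C(=C)C | target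

**Step count and risks**

Total step count: 13. Longest linear sequence: 13 steps (from 1).

Steps most likely to fail:

1. Step 11. The in-flask oxygenation may fail through premature protonation of the samarium enolate, through consumption of the oxidant by residual divalent samarium, or through addition of the enolate to the sulfonimine instead of oxygen transfer. Fallback (known chemistry, two operations): from aldehyde 15 the cyclization is run with SmI2, HMPA and t-BuOH in THF at −78 °C, so that the enolate is protonated and the C3-unoxygenated hydroxy lactone F1 should result (its C3 epimers are of no consequence). The dianion of F1 (LiN(i-Pr)2, THF, −78 °C) is then hydroxylated with the same oxaziridine on the convex face, and the route is rejoined at diol 17.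

2. Step 3. Loss of enolate geometry or of facial control in the boron-mediated rearrangement would erode the diastereo- and enantioselectivity at C5 and C10. Fallback: from ester 5 a conventional Ireland–Claisen rearrangement (LiN(i-Pr)2, THF, −78 °C; Me3SiCl; warming to rt) through the trimethylsilyl ketene acetal F2 should give the racemic acid F3 with the same relative configuration. Resolution through the crystalline 1-phenylethylammonium salt F4 [from the amine enantiomer that crystallizes with the (2R,3R)-acid] and acidification rejoins the route at acid 7.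

3. Step 13. Slow acylation of the hindered tertiary hydroxyl at 90 °C leaves time for Z→E isomerization of the angeloyl unit and for acyl migration from C8. Fallback: from hydroxy acetate 18, acylation with 2-[bis(2,2,2-trifluoroethoxy)phosphoryl]propanoic acid and DCC (through the phosphonoketene, which acylates tertiary alcohols) should give phosphonopropanoate ester F5. Still–Gennari olefination of F5 (KN(SiMe3)2, 18-crown-6, THF, −78 °C, then acetaldehyde) builds the (Z)-2-methylbut-2-enoate on the molecule and rejoins the route at target 21.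

**Further compounds**

F1 | step 11 | (3RS,3aR,4S,6R,7R,7aS)-6-ethenyl-4-hydroxy-3,6-dimethyl-7-(prop-1-en-2-yl)hexahydro-1-benzofuran-2(3H)-one (C3 epimers) | C=C[C@@]1(C)C[C@H](O)[C@@H]2[C@@H](OC(=O)C2C)[C@@H]1C(=C)C
F2 | step 3 | trimethylsilyl ketene acetal of ester 5 (isopropenyl cis to the allyloxy oxygen) | C=C(C)/C=C(\OC/C=C(\C)CCO[Si](C)(C)C(C)(C)C)O[Si](C)(C)C
F3 | step 3 | racemic (2R*,3R*)-3-{2-[(tert-butyldimethylsilyl)oxy]ethyl}-3-methyl-2-(prop-1-en-2-yl)pent-4-enoic acid (both enantiomers) | C=C[C@@](C)(CCO[Si](C)(C)C(C)(C)C)[C@@H](C(C)=C)C(=O)O.C=C[C@](C)(CCO[Si](C)(C)C(C)(C)C)[C@H](C(C)=C)C(=O)O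
F4 | step 3 | 1-phenylethylammonium (2R,3R)-3-{2-[(tert-butyldimethylsilyl)oxy]ethyl}-3-methyl-2-(prop-1-en-2-yl)pent-4-enoate (hand of the amine not drawn) | C=C[C@@](C)(CCO[Si](C)(C)C(C)(C)C)[C@@H](C(C)=C)C(=O)[O-].CC([NH3+])c1ccccc1
F5 | step 13 | (3S,3aR,4S,6R,7R,7aS)-4-acetoxy-6-ethenyl-3,6-dimethyl-2-oxo-7-(prop-1-en-2-yl)octahydro-1-benzofuran-3-yl 2-[bis(2,2,2-trifluoroethoxy)phosphoryl]propanoate | C=C[C@@]1(C)C[C@H](OC(C)=O)[C@@H]2[C@@H](OC(=O)[C@@]2(C)OC(=O)C(C)P(=O)(OCC(F)(F)F)OCC(F)(F)F)[C@@H]1C(=C)C
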